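**Plan**

1. Numbering (germacrane): ring C1–C10; γ-lactone O–C6 and C7–C11(=C13)–C12(=O); C14 = the CH2O carbon on C10; C15 = CH3 on C4.
2. Retrosynthetic cuts, in order: C10–C14 (alkenyl bromide + acyloxymethyl metal); C7–C8 (opens the ten-membered ring to an allylstannane aldehyde); C11–C13 and the butenolide (γ-hydroxy ynoate, C6–C7 from methyl propiolate); C8–C9 (Weinreb amide + ROCH2Li); C1=C10 (bromo-olefination). C1–C6 with C15 come from neryl acetate.
3. Forward order: open chain carrying the (Z)-C4=C5 and ring-cis C1=C10(Br) alkenes, then the butenolide (lactone ring first), then the ten-membered ring by C7–C8 closure (which also creates the exocyclic methylene), then the ester side chain last.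
4. Stereochemistry: C9 by CBS reduction; C6 by catalytic asymmetric alkynylation; C7 and C8 in the ring closure (attack anti to C5 on the butenolide, Felkin–Anh at the α-acetoxy aldehyde); the side-chain centre from (R)-2-methylbutanoic acid; alkene geometries from nerol and from the (E)-selective bromo-olefination.
5. Feature behind the key event: C10 is an sp2 carbon of the ring-cis C1=C10 alkene of the ten-membered ring, so its bromide is replaced with retention. C14 is an O-acyl methylene (acetal-type carbon), electrophilic as the iodomethyl ester but nucleophilic after zinc insertion (carbonyl-chelated zinc carbenoid). Two electrophilic carbons are thus joined by polarity reversal, and the whole ester arrives intact, so 8-OH, 9-OAc and the C14 ester never have to be differentiated.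

Key step: step 18

Remarks on the chemistry:
- (R)-2-Methylbutanoic acid is taken as commercially available (it is also accessible by asymmetric hydrogenation of tiglic acid).
- The 1-ethoxyethyl acetal carbon in 8–12 and 15–22 is carried as a mixture of epimers and is left undefined in the SMILES; it is removed in step 13.
- The ProPhenol enantiomer in step 9 is the one that delivers the alkynyl group to the Si face of the enal; it is written as (S,S) on the usual model, and the (R,R)-ligand is used if the sense is opposite.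

Step 1
Reactants: 1 neryl acetate [(2Z)-3,7-dimethylocta-2,6-dien-1-yl acetate]
Product: 2 (2Z)-3-methyl-6-oxohex-2-en-1-yl acetate
Conditions: O3 (1.0 equiv), pyridine, CH2Cl2, −78 °C; then Me2S, −78 → 25 °C
Reagents that add atoms: ozone, O=[O+][O-]
Why: Chemoselective ozonolysis, in which the electron-rich terminal trisubstituted alkene reacts before the alkene deactivated by the allylic acetate, so C1 is unveiled as the aldehyde while the (Z)-C4=C5 bond and C15 of nerol are kept (no new stereocentre).

Step 2
Reactants: 3 methyl [bis(2,2,2-trifluoroethoxy)phosphoryl]acetate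
Product: 4 methyl bromo[bis(2,2,2-trifluoroethoxy)phosphoryl]acetate
Conditions: NaH, THF, 0 °C; then NBS, −78 → 0 °C
Reagents that add atoms: N-bromosuccinimide, O=C1CCC(=O)N1Br
Why: Electrophilic α-bromination of the sodium phosphonoacetate should give the bromo Still–Gennari-type olefination reagent (no stereochemical issue).

Step 3
Reactants: 2 (2Z)-3-methyl-6-oxohex-2-en-1-yl acetate, 4 methyl bromo[bis(2,2,2-trifluoroethoxy)phosphoryl]acetate
Product: 5 methyl (2E,6Z)-8-acetoxy-2-bromo-6-methylocta-2,6-dienoate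
Conditions: 4, KOt-Bu, 18-crown-6, THF, −78 °C; then 2, −78 °C
Reagents that add atoms: none
Why: Horner–Wadsworth–Emmons olefination with the bis(trifluoroethyl) bromophosphonoacetate (Still–Gennari-type kinetic control) should place the chain cis to the ester, i.e. give the (E)-α-bromoacrylate, which fixes the ring-cis C1=C10 geometry and installs the C10 bromide.

Step 4
Reactants: 5 methyl (2E,6Z)-8-acetoxy-2-bromo-6-methylocta-2,6-dienoate
Product: 6 (2E,6Z)-2-bromo-8-hydroxy-N-methoxy-N,6-dimethylocta-2,6-dienamide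
Conditions: MeNH(OMe)·HCl, AlMe3 (excess), CH2Cl2, 0 → 25 °C; aq. HCl/Rochelle salt
Reagents that add atoms: N,O-dimethylhydroxylamine hydrochloride, CNOC.Cl
Why: Weinreb aminolysis with the aluminium amide should convert the conjugated ester into the N-methoxy-N-methylamide and at the same time cleave the allylic acetate (freeing the C6 hydroxyl) without touching the alkenyl bromide.

Step 5
Reactants: 7 (tributylstannyl)methanol
Product: 8 tributyl[(1-ethoxyethoxy)methyl]stannane
Conditions: ethyl vinyl ether, PPTS (cat.), CH2Cl2, 0 → 25 °C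
Reagents that add atoms: ethyl vinyl ether, C=COCC
Why: Acid-catalysed addition of the alcohol to the enol ether (acetal formation) should give the protected precursor of a hydroxymethyl anion equivalent.

Step 6
Reactants: 6 (2E,6Z)-2-bromo-8-hydroxy-N-methoxy-N,6-dimethylocta-2,6-dienamide, 8 tributyl[(1-ethoxyethoxy)methyl]stannane
Product: 10 (3E,7Z)-3-bromo-1-(1-ethoxyethoxy)-9-hydroxy-7-methylnona-3,7-dien-2-one, via alkoxymethyllithium 9 (not isolated)
Conditions: 8 (2.3 equiv), n-BuLi (2.3 equiv), THF, −78 °C; then 6, −78 °C; aq. NH4Cl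
Reagents that add atoms: none
Why: Tin–lithium exchange gives the α-alkoxymethyllithium, which should add once to the Weinreb amide (chelated tetrahedral intermediate) to give the C9 ketone carrying C8, the first equivalent being consumed by the hydroxyl.

Step 7
Reactants: 10 (3E,7Z)-3-bromo-1-(1-ethoxyethoxy)-9-hydroxy-7-methylnona-3,7-dien-2-one
Product: 11 (2S,3E,7Z)-3-bromo-1-(1-ethoxyethoxy)-7-methylnona-3,7-diene-2,9-diol
Conditions: (R)-Me-CBS (0.2 equiv), catecholborane, toluene, −78 °C
Reagents that add atoms: none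
Why: Corey–Bakshi–Shibata reduction, in which the α-bromovinyl group acts as the large substituent, should deliver hydride to one face of the ketone and set C9 by reagent control (the (R)-catalyst giving the (S)-carbinol, which is the C9 arrangement of the target).

Step 8
Reactants: 11 (2S,3E,7Z)-3-bromo-1-(1-ethoxyethoxy)-7-methylnona-3,7-diene-2,9-diol
Product: 12 (2Z,6E,8S)-7-bromo-9-(1-ethoxyethoxy)-8-hydroxy-3-methylnona-2,6-dienal
Conditions: TEMPO (10 mol%), PhI(OAc)2, CH2Cl2, 0 → 25 °C
Reagents that add atoms: none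
Why: Oxoammonium (TEMPO) oxidation is selective for the primary allylic alcohol over the secondary one and should give the neral-type (Z)-enal without isomerisation.

Step 9
Reactants: 12 (2Z,6E,8S)-7-bromo-9-(1-ethoxyethoxy)-8-hydroxy-3-methylnona-2,6-dienal, 13 methyl propiolate
Product: 15 methyl (4R,5Z,9E,11S)-10-bromo-12-(1-ethoxyethoxy)-4,11-dihydroxy-6-methyldodeca-5,9-dien-2-ynoate, via zinc acetylide 14 (not isolated)
Conditions: 13 (3 equiv), Me2Zn (3.5 equiv), (S,S)-ProPhenol (20 mol%), Ph3P=O (40 mol%), toluene, 4 °C; aq. NH4Cl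
Reagents that add atoms: none
Why: Dinuclear zinc–ProPhenol-catalysed asymmetric alkynylation of the α,β-unsaturated aldehyde should add the alkynylzinc to the Si face and set C6 (4R in 15), the methylzinc species tolerating the hydroxyl, the acetal and the alkenyl bromide.

Step 10
Reactants: 15 methyl (4R,5Z,9E,11S)-10-bromo-12-(1-ethoxyethoxy)-4,11-dihydroxy-6-methyldodeca-5,9-dien-2-ynoate
Product: 18 (5R)-5-[(1Z,5E,7S)-6-bromo-8-(1-ethoxyethoxy)-7-hydroxy-2-methylocta-1,5-dien-1-yl]-3-iodofuran-2(5H)-one, via stannyl enoate 16 (not isolated), via stannyl butenolide 17 (not isolated)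
Conditions: Bu3SnH (1.2 equiv), Pd(PPh3)4 (2 mol%), THF, 0 °C; then SiO2, CH2Cl2, 25 °C; then I2, CH2Cl2, 0 °C
Reagents that add atoms: iodine, II
Why: Palladium-catalysed syn-hydrostannation of the ynoate puts tin α to the ester and hydrogen on C7, so the C6 hydroxyl and the ester are cis and lactonise to the butenolide, and iododestannylation with retention should then give the 3-iodobutenolide with C6 untouched.

Step 11
Reactants: 18 (5R)-5-[(1Z,5E,7S)-6-bromo-8-(1-ethoxyethoxy)-7-hydroxy-2-methylocta-1,5-dien-1-yl]-3-iodofuran-2(5H)-one, 19 tributyl(iodomethyl)stannane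
Product: 21 (5R)-5-[(1Z,5E,7S)-6-bromo-8-(1-ethoxyethoxy)-7-hydroxy-2-methylocta-1,5-dien-1-yl]-3-[(tributylstannyl)methyl]furan-2(5H)-one, via stannylmethylzinc iodide 20 (not isolated)
Conditions: 19, Zn dust (TMSCl/BrCH2CH2Br-activated), THF, 25 °C; then 18, Pd(PPh3)4 (5 mol%), THF, 25 °C
Reagents that add atoms: none
Why: Negishi coupling of the electron-poor alkenyl iodide (far faster oxidative addition than the hindered alkenyl bromide) with the α-stannylmethylzinc reagent should give the 2-(alkoxycarbonyl)allylstannane; no stereocentre is affected and no allylic ester is yet present to be ionised by Pd(0).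

Step 12
Reactants: 21 (5R)-5-[(1Z,5E,7S)-6-bromo-8-(1-ethoxyethoxy)-7-hydroxy-2-methylocta-1,5-dien-1-yl]-3-[(tributylstannyl)methyl]furan-2(5H)-one
Product: 22 (5R)-5-[(1Z,5E,7S)-7-acetoxy-6-bromo-8-(1-ethoxyethoxy)-2-methylocta-1,5-dien-1-yl]-3-[(tributylstannyl)methyl]furan-2(5H)-one
Conditions: Ac2O, pyridine, DMAP (5 mol%), CH2Cl2, 0 °C
Reagents that add atoms: acetic anhydride, CC(=O)OC(C)=O
Why: Standard acylation of the only free hydroxyl (C9) installs the acetate of the target, pyridine being too weak a base to epimerise the butenolide γ-position.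

Step 13
Reactants: 22 (5R)-5-[(1Z,5E,7S)-7-acetoxy-6-bromo-8-(1-ethoxyethoxy)-2-methylocta-1,5-dien-1-yl]-3-[(tributylstannyl)methyl]furan-2(5H)-one
Product: 23 (5R)-5-[(1Z,5E,7S)-7-acetoxy-6-bromo-8-hydroxy-2-methylocta-1,5-dien-1-yl]-3-[(tributylstannyl)methyl]furan-2(5H)-one
Conditions: PPTS (10 mol%), MeOH, 0 → 25 °C
Reagents that add atoms: none
Why: Acid-catalysed transacetalisation should remove the 1-ethoxyethyl group under conditions too mild for protodestannylation of the electron-poor allylstannane or for acetyl migration.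

Step 14
Reactants: 23 (5R)-5-[(1Z,5E,7S)-7-acetoxy-6-bromo-8-hydroxy-2-methylocta-1,5-dien-1-yl]-3-[(tributylstannyl)methyl]furan-2(5H)-one
Product: 24 (5R)-5-[(1Z,5E,7S)-7-acetoxy-6-bromo-2-methyl-8-oxoocta-1,5-dien-1-yl]-3-[(tributylstannyl)methyl]furan-2(5H)-one
Conditions: Dess–Martin periodinane, NaHCO3, CH2Cl2, 0 °C; used crude
Reagents that add atoms: none
Why: Buffered Dess–Martin oxidation should give the α-acetoxy aldehyde (C8) without epimerisation at C9 or migration of the C1=C10 double bond.

Step 15
Reactants: 24 (5R)-5-[(1Z,5E,7S)-7-acetoxy-6-bromo-2-methyl-8-oxoocta-1,5-dien-1-yl]-3-[(tributylstannyl)methyl]furan-2(5H)-one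
Product: 25 (3aR,4S,5S,6E,10Z,11aR)-6-bromo-4-hydroxy-10-methyl-3-methylidene-2-oxo-2,3,3a,4,5,8,9,11a-octahydrocyclodeca[b]furan-5-yl acetate
Conditions: BF3·OEt2 (2 equiv), CH2Cl2 (0.002 M, slow addition of 24), −78 °C; aq. NaHCO3
Reagents that add atoms: none
Why: Lewis-acid-promoted intramolecular SE2′ addition of the allylstannane to the aldehyde (Keck-type allylation, open transition state, high dilution) should close the ten-membered ring at C7–C8 and create the exocyclic methylene: C7 is attacked on the butenolide face anti to the C5 alkenyl group (trans-lactone) and the aldehyde reacts in the Felkin–Anh sense with the C9 acetoxy group antiperiplanar (8,9-anti), which together give the 7,8-syn array that an open transition state also prefers.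

Step 16
Reactants: 26 (2R)-2-methylbutanoic acid, 27 chloroiodomethane
Product: 28 chloromethyl (2R)-2-methylbutanoate
Conditions: 27 (4 equiv), Cs2CO3 (0.6 equiv), DMF, 25 °C
Reagents that add atoms: none
Why: SN2 O-alkylation of the caesium carboxylate at the iodine-bearing carbon (iodide is the better leaving group) should give the chloromethyl ester without enolising the α-stereocentre.

Step 17
Reactants: 28 chloromethyl (2R)-2-methylbutanoate
Product: 29 iodomethyl (2R)-2-methylbutanoate
Conditions: NaI, acetone, 25 °C, dark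
Reagents that add atoms: sodium iodide, [Na+].[I-]
Why: Finkelstein halide exchange (NaCl precipitates from acetone) should give the iodomethyl ester needed for zinc insertion.

Step 18
Reactants: 25 (3aR,4S,5S,6E,10Z,11aR)-6-bromo-4-hydroxy-10-methyl-3-methylidene-2-oxo-2,3,3a,4,5,8,9,11a-octahydrocyclodeca[b]furan-5-yl acetate, 29 iodomethyl (2R)-2-methylbutanoate
Product: 31 [(3aR,4S,5R,6Z,10Z,11aR)-5-acetoxy-4-hydroxy-10-methyl-3-methylidene-2-oxo-2,3,3a,4,5,8,9,11a-octahydrocyclodeca[b]furan-6-yl]methyl (2R)-2-methylbutanoate, via acyloxymethylzinc iodide 30 (not isolated)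
Conditions: 29, Zn dust (activated), THF, 10 → 25 °C (gives 30, 3 equiv); then 25, Pd(OAc)2 (5 mol%), SPhos (10 mol%), THF, 25 °C
Reagents that add atoms: none
Why: Proposed new method: zinc inserts into the C–I bond of 29 to give the carbonyl-chelated zinc carbenoid 30, in which the acetal-type carbon C14 has changed from electrophile to nucleophile; Pd(0) then adds oxidatively to the C10–Br bond of 25 with retention, 30 transmetalates, and reductive elimination forms C10–C14 (Negishi coupling). The closest known reactions are Negishi couplings of functionalised alkylzinc iodides with alkenyl halides, the use of (acyloxymethyl)zinc and -copper reagents as hydroxymethyl anion equivalents, and the Suzuki coupling of potassium acetoxymethyltrifluoroborate with aryl halides, which shows that a Pd–CH2OC(O)R species undergoes reductive elimination. No ring is closed and no stereocentre is formed: the ring-cis C1=C10 geometry is that of the bromide, and the (R) centre of the ester is untouched because the reagent is non-basic. The step needs selectivity for C(sp2)–Br oxidative addition over ionisation of the allylic C9 acetate (and of the allylic ester in the product), over insertion of the alkenylpalladium into the exocyclic methylene lactone and over protonation of 30 by the C8 hydroxyl; a bulky electron-rich ligand that makes oxidative addition and transmetalation fast at room temperature, the absence of base and an excess of 30 should secure this. Because the complete acyloxymethyl unit is delivered, the 8-OH, 9-OAc and C14 ester groups never have to be told apart by acylation.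

**Compound list**

1 | neryl acetate, (2Z)-3,7-dimethylocta-2,6-dien-1-yl acetate | CC(=O)OC/C=C(/C)CCC=C(C)C | starting material
2 | (2Z)-3-methyl-6-oxohex-2-en-1-yl acetate | CC(=O)OC/C=C(/C)CCC=O | intermediate
3 | methyl [bis(2,2,2-trifluoroethoxy)phosphoryl]acetate | COC(=O)CP(=O)(OCC(F)(F)F)OCC(F)(F)F | starting material
4 | methyl bromo[bis(2,2,2-trifluoroethoxy)phosphoryl]acetate | COC(=O)C(Br)P(=O)(OCC(F)(F)F)OCC(F)(F)F | intermediate
5 | methyl (2E,6Z)-8-acetoxy-2-bromo-6-methylocta-2,6-dienoate | CC(=O)OC/C=C(/C)CC/C=C(/Br)C(=O)OC | intermediate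
6 | (2E,6Z)-2-bromo-8-hydroxy-N-methoxy-N,6-dimethylocta-2,6-dienamide | OC/C=C(/C)CC/C=C(/Br)C(=O)N(C)OC | intermediate
7 | (tributylstannyl)methanol | OC[Sn](CCCC)(CCCC)CCCC | starting material
8 | tributyl[(1-ethoxyethoxy)methyl]stannane | CCOC(C)OC[Sn](CCCC)(CCCC)CCCC | intermediate
9 | [(1-ethoxyethoxy)methyl]lithium | [Li]COC(C)OCC | intermediate
10 | (3E,7Z)-3-bromo-1-(1-ethoxyethoxy)-9-hydroxy-7-methylnona-3,7-dien-2-one | OC/C=C(/C)CC/C=C(/Br)C(=O)COC(C)OCC | intermediate
11 | (2S,3E,7Z)-3-bromo-1-(1-ethoxyethoxy)-7-methylnona-3,7-diene-2,9-diol | OC/C=C(/C)CC/C=C(/Br)[C@@H](O)COC(C)OCC | intermediate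
12 | (2Z,6E,8S)-7-bromo-9-(1-ethoxyethoxy)-8-hydroxy-3-methylnona-2,6-dienal | O=C/C=C(/C)CC/C=C(/Br)[C@@H](O)COC(C)OCC | intermediate
13 | methyl propiolate | C#CC(=O)OC | starting material
14 | methyl(3-methoxy-3-oxoprop-1-yn-1-yl)zinc | C[Zn]C#CC(=O)OC | intermediate
15 | methyl (4R,5Z,9E,11S)-10-bromo-12-(1-ethoxyethoxy)-4,11-dihydroxy-6-methyldodeca-5,9-dien-2-ynoate | COC(=O)C#C[C@H](O)/C=C(/C)CC/C=C(/Br)[C@@H](O)COC(C)OCC | intermediate
16 | methyl (2E,4R,5Z,9E,11S)-10-bromo-12-(1-ethoxyethoxy)-4,11-dihydroxy-6-methyl-2-(tributylstannyl)dodeca-2,5,9-trienoate | COC(=O)/C([Sn](CCCC)(CCCC)CCCC)=C\[C@H](O)/C=C(/C)CC/C=C(/Br)[C@@H](O)COC(C)OCC | intermediate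
17 | (5R)-5-[(1Z,5E,7S)-6-bromo-8-(1-ethoxyethoxy)-7-hydroxy-2-methylocta-1,5-dien-1-yl]-3-(tributylstannyl)furan-2(5H)-one | O=C1O[C@H](/C=C(/C)CC/C=C(/Br)[C@@H](O)COC(C)OCC)C=C1[Sn](CCCC)(CCCC)CCCC | intermediate
18 | (5R)-5-[(1Z,5E,7S)-6-bromo-8-(1-ethoxyethoxy)-7-hydroxy-2-methylocta-1,5-dien-1-yl]-3-iodofuran-2(5H)-one | O=C1O[C@H](/C=C(/C)CC/C=C(/Br)[C@@H](O)COC(C)OCC)C=C1I | intermediate
19 | tributyl(iodomethyl)stannane | ICC[Sn](CCCC)(CCCC)CCCC is not meant; correct structure: IC[Sn](CCCC)(CCCC)CCCC | starting material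
20 | [(tributylstannyl)methyl]zinc iodide | I[Zn]C[Sn](CCCC)(CCCC)CCCC | intermediate
21 | (5R)-5-[(1Z,5E,7S)-6-bromo-8-(1-ethoxyethoxy)-7-hydroxy-2-methylocta-1,5-dien-1-yl]-3-[(tributylstannyl)methyl]furan-2(5H)-one | O=C1O[C@H](/C=C(/C)CC/C=C(/Br)[C@@H](O)COC(C)OCC)C=C1C[Sn](CCCC)(CCCC)CCCC | intermediate
22 | (5R)-5-[(1Z,5E,7S)-7-acetoxy-6-bromo-8-(1-ethoxyethoxy)-2-methylocta-1,5-dien-1-yl]-3-[(tributylstannyl)methyl]furan-2(5H)-one | O=C1O[C@H](/C=C(/C)CC/C=C(/Br)[C@@H](OC(C)=O)COC(C)OCC)C=C1C[Sn](CCCC)(CCCC)CCCC | intermediate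
23 | (5R)-5-[(1Z,5E,7S)-7-acetoxy-6-bromo-8-hydroxy-2-methylocta-1,5-dien-1-yl]-3-[(tributylstannyl)methyl]furan-2(5H)-one | O=C1O[C@H](/C=C(/C)CC/C=C(/Br)[C@@H](OC(C)=O)CO)C=C1C[Sn](CCCC)(CCCC)CCCC | intermediate
24 | (5R)-5-[(1Z,5E,7S)-7-acetoxy-6-bromo-2-methyl-8-oxoocta-1,5-dien-1-yl]-3-[(tributylstannyl)methyl]furan-2(5H)-one | O=C1O[C@H](/C=C(/C)CC/C=C(/Br)[C@@H](OC(C)=O)C=O)C=C1C[Sn](CCCC)(CCCC)CCCC | intermediate
25 | (3aR,4S,5S,6E,10Z,11aR)-6-bromo-4-hydroxy-10-methyl-3-methylidene-2-oxo-2,3,3a,4,5,8,9,11a-octahydrocyclodeca[b]furan-5-yl acetate | C=C1C(=O)O[C@@H]2/C=C(/C)CC/C=C(/Br)[C@@H](OC(C)=O)[C@@H](O)[C@@H]12 | intermediate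
26 | (2R)-2-methylbutanoic acid | CC[C@@H](C)C(=O)O | starting material
27 | chloroiodomethane | ClCI | starting material
28 | chloromethyl (2R)-2-methylbutanoate | CC[C@@H](C)C(=O)OCCl | intermediate
29 | iodomethyl (2R)-2-methylbutanoate | CC[C@@H](C)C(=O)OCI | intermediate
30 | ({[(2R)-2-methylbutanoyl]oxy}methyl)zinc iodide | CC[C@@H](C)C(=O)OC[Zn]I | intermediate
31 | [(3aR,4S,5R,6Z,10Z,11aR)-5-acetoxy-4-hydroxy-10-methyl-3-methylidene-2-oxo-2,3,3a,4,5,8,9,11a-octahydrocyclodeca[b]furan-6-yl]methyl (2R)-2-methylbutanoate | C=C1C(=O)O[C@@H]2/C=C(/C)CC/C=C(/COC(=O)[C@H](C)CC)[C@@H](OC(C)=O)[C@@H](O)[C@@H]12 | target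

(The SMILES of compound 19 is IC[Sn](CCCC)(CCCC)CCCC.)

Total step count: 18. Longest linear sequence: 14 steps (1, 3, 4, 6–15, 18).

**Steps most likely to fail**

Step 18. The zinc carbenoid may be lost by protonation or α-elimination before it transmetalates. Pd(0) may also ionise the allylic C9 acetate or the newly formed allylic ester, or the alkenylpalladium may insert into the exocyclic methylene lactone. The fallback separates C–C bond formation from acylation, sets out from 25 and comes back at 31. A Kosugi–Migita–Stille hydroxymethylation of 25 with (tributylstannyl)methanol 7 (Pd(PPh3)4, dioxane, 80 °C) should give (3aR,4S,5R,6Z,10Z,11aR)-4-hydroxy-6-(hydroxymethyl)-10-methyl-3-methylidene-2-oxo-2,3,3a,4,5,8,9,11a-octahydrocyclodeca[b]furan-5-yl acetate F1. Its primary allylic hydroxyl is then acylated in preference to the hindered secondary C8 hydroxyl with acid 26 (EDC·HCl, cat. DMAP, CH2Cl2, 0 °C) to give 31.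

Step 15. The forming ten-membered ring may override the open, Felkin-controlled transition state, so that the aldehyde reacts on its other face (poor facial selectivity at C8); intermolecular allylation may also compete. The fallback sets C8 by hydride delivery instead of by the C–C bond formation, sets out from 24 and comes back at 25. Whatever ring-closed material carries the wrong C8 configuration, the C8 epimer of 25 F2 (also expected when 24 is cyclised through a closed transition state after transmetalation with SnCl4), is oxidised with Dess–Martin periodinane to the 8-oxo analogue of 25 F3. Luche reduction (NaBH4, CeCl3·7H2O, MeOH, −78 °C) should then add hydride anti to the C9 acetoxy group and return 25, leaving the methylene lactone untouched.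

Step 11. Zinc insertion into the α-stannyl iodide may be incomplete, or the allylstannane product may be consumed by Stille-type coupling with remaining 18. The fallback replaces tin by silicon, sets out from 18 and comes back at 25. Negishi coupling of 18 with (trimethylsilyl)methylzinc chloride (from Me3SiCH2MgCl and ZnCl2; Pd(PPh3)4, THF, 25 °C) should give the allylsilane alcohol (5R)-5-[(1Z,5E,7S)-6-bromo-8-(1-ethoxyethoxy)-7-hydroxy-2-methylocta-1,5-dien-1-yl]-3-[(trimethylsilyl)methyl]furan-2(5H)-one F4. Acetylation as in step 12 gives the acetate F5, acetal cleavage as in step 13 gives the primary alcohol F6, and Dess–Martin oxidation as in step 14 gives the aldehyde F7. An intramolecular Hosomi–Sakurai reaction of F7 (TiCl4, CH2Cl2, high dilution, −78 → −40 °C), with the same stereochemical arguments as in step 15, should then close the ring to 25.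

Further compounds
F1 | step 18 | (3aR,4S,5R,6Z,10Z,11aR)-4-hydroxy-6-(hydroxymethyl)-10-methyl-3-methylidene-2-oxo-2,3,3a,4,5,8,9,11a-octahydrocyclodeca[b]furan-5-yl acetate | C=C1C(=O)O[C@@H]2/C=C(/C)CC/C=C(/CO)[C@@H](OC(C)=O)[C@@H](O)[C@@H]12
F2 | step 15 | C8 epimer of 25 (C4 epimer in the ring numbering of 25) | C=C1C(=O)O[C@@H]2/C=C(/C)CC/C=C(/Br)[C@@H](OC(C)=O)[C@H](O)[C@@H]12
F3 | step 15 | 8-oxo analogue of 25 (ketone in place of the C8 carbinol) | C=C1C(=O)O[C@@H]2/C=C(/C)CC/C=C(/Br)[C@@H](OC(C)=O)C(=O)[C@@H]12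
F4 | step 11 | (5R)-5-[(1Z,5E,7S)-6-bromo-8-(1-ethoxyethoxy)-7-hydroxy-2-methylocta-1,5-dien-1-yl]-3-[(trimethylsilyl)methyl]furan-2(5H)-one | O=C1O[C@H](/C=C(/C)CC/C=C(/Br)[C@@H](O)COC(C)OCC)C=C1C[Si](C)(C)C
F5 | step 11 | (5R)-5-[(1Z,5E,7S)-7-acetoxy-6-bromo-8-(1-ethoxyethoxy)-2-methylocta-1,5-dien-1-yl]-3-[(trimethylsilyl)methyl]furan-2(5H)-one | O=C1O[C@H](/C=C(/C)CC/C=C(/Br)[C@@H](OC(C)=O)COC(C)OCC)C=C1C[Si](C)(C)C
F6 | step 11 | (5R)-5-[(1Z,5E,7S)-7-acetoxy-6-bromo-8-hydroxy-2-methylocta-1,5-dien-1-yl]-3-[(trimethylsilyl)methyl]furan-2(5H)-one | O=C1O[C@H](/C=C(/C)CC/C=C(/Br)[C@@H](OC(C)=O)CO)C=C1C[Si](C)(C)C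
F7 | step 11 | (5R)-5-[(1Z,5E,7S)-7-acetoxy-6-bromo-2-methyl-8-oxoocta-1,5-dien-1-yl]-3-[(trimethylsilyl)methyl]furan-2(5H)-one | O=C1O[C@H](/C=C(/C)CC/C=C(/Br)[C@@H](OC(C)=O)C=O)C=C1C[Si](C)(C)C
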